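The target, triacontan-30-olide (C30H58O2), is one 31-membered lactone ring: ring oxygen, carbonyl carbon C1 and methylenes C2–C30 (these lactone numbers are used for all intermediates). It has no stereocentre, so nothing stereochemical has to be set.
Enabling feature: the methylene run C16–C21 lies opposite the ester in this ring and bears no functional group, so C17–C20 can be carried as a conjugated 1,3-diyne whose central bond C18–C19 joins two alkyne termini.
Retrosynthesis: (a) desaturate C17–C20 to the diyne; (b) cut C18–C19, which opens the ring; (c) cut the ester bond O–C1; (d) cut the alkyl–alkynyl bond C20–C21 in the alcohol half.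
Forward: acetylide alkylation (C20–C21) gives the C12 alkynol, esterification (O–C1) joins it to the C18 alkynoic acid, oxidative alkyne–alkyne coupling (C18–C19) closes the only ring, and hydrogenation returns C17–C20 to methylenes.

Key step: step 3

Step 1
Reactants: 1 10-bromodecan-1-ol; 2 lithium acetylide–ethylenediamine complex, LiC≡CH·H2NCH2CH2NH2
Product: 3 dodec-11-yn-1-ol
Conditions: LiC≡CH·H2NCH2CH2NH2 (3 equiv), DMSO, 15 °C to rt; aq. NH4Cl
Reagents that add atoms: lithium acetylide–ethylenediamine complex (compound 2), [Li]C#C.NCCN
Why: Acetylide alkylation (SN2) at an unhindered primary bromide in a dipolar aprotic solvent, a standard entry to ω-alkyn-1-ols from ω-bromoalkan-1-ols; one equivalent of reagent is spent on the hydroxyl proton, and the excess acetylide, the softer carbon nucleophile, should outcompete the aggregated lithium alkoxide for the bromide.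

Step 2
Reactants: 3 dodec-11-yn-1-ol; 4 octadec-17-ynoic acid
Product: 5 dodec-11-yn-1-yl octadec-17-ynoate
Conditions: DCC (1.1 equiv), DMAP (0.1 equiv), CH2Cl2, 0 °C to rt
Reagents that add atoms: none
Why: Steglich esterification, in which DCC activates the acid, DMAP relays the acyl group to the unhindered primary alcohol, and both terminal alkynes are spectators under these neutral conditions.

Step 3
Reactants: 5 dodec-11-yn-1-yl octadec-17-ynoate
Product: 6 triaconta-17,19-diyn-30-olide (1-oxacyclohentriaconta-18,20-diyn-2-one)
Conditions: Cu(OAc)2 (10 equiv), pyridine, 60 °C; 5 in pyridine added by syringe pump over 12 h (final ca. 1 mM), then 2 h; aq. NH4Cl/EDTA wash, silica filtration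
Reagents that add atoms: none
Why: Pyridine-assisted exchange of each acidic C(sp)–H for copper gives acetylides at C18 and C19, which pair in an acetylide-bridged dinuclear copper species; its collapse forms the C18–C19 bond while two divalent copper centres are reduced to monovalent copper, so each coupling consumes two Cu(OAc)2 and leaves two CuOAc and two AcOH. This is the Eglinton variant of the Glaser oxidative homocoupling of terminal alkynes, a known way to close large carbocycles and macrolides from α,ω-diynes. The single ring closes end to end as a 31-membered macrocyclization with both triple bonds inside the ring, and a ring of this size should hold the linear C16–C21 rod without strain. No stereocentre is formed. The selectivity needed is ring closure over intermolecular coupling to the 62-membered cyclic dimer and open-chain oligomers; it rests on the slow addition into a large excess of Cu(OAc)2, which keeps the standing concentration of uncoupled alkyne very low. Regiochemistry is not in question because the two reacting ends are the only terminal alkynes present, and the ester is inert to Cu(OAc)2 in pyridine.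

Step 4
Reactants: 6 triaconta-17,19-diyn-30-olide
Product: 7 triacontan-30-olide (oxacyclohentriacontan-2-one)
Conditions: H2 (1 atm), 10% Pd/C, EtOAc/THF, rt
Reagents that add atoms: none
Why: Heterogeneous catalytic hydrogenation, in which the conjugated diyne takes up four equivalents of H2 on the palladium surface to give the C17–C20 tetramethylene unit, while the lactone, whose C–O bonds are remote from the unsaturation and not prone to hydrogenolysis, is untouched and no stereocentre arises.

Compound list
1 | 10-bromodecan-1-ol | OCCCCCCCCCCBr | starting material
2 | lithium acetylide–ethylenediamine complex | [Li]C#C.NCCN | starting material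
3 | dodec-11-yn-1-ol | OCCCCCCCCCCC#C | intermediate
4 | octadec-17-ynoic acid (17-octadecynoic acid) | C#CCCCCCCCCCCCCCCCC(=O)O | starting material
5 | dodec-11-yn-1-yl octadec-17-ynoate | C#CCCCCCCCCCCCCCCCC(=O)OCCCCCCCCCCC#C | intermediate
6 | triaconta-17,19-diyn-30-olide (1-oxacyclohentriaconta-18,20-diyn-2-one) | O=C1CCCCCCCCCCCCCCCC#CC#CCCCCCCCCCCO1 | intermediate
7 | triacontan-30-olide (oxacyclohentriacontan-2-one) | O=C1CCCCCCCCCCCCCCCCCCCCCCCCCCCCCO1 | target

Total step count: 4
Longest linear sequence: 4 steps (1 → 3 → 5 → 6 → 7)

Steps most likely to fail

First, the ring closure of step 3. Intermolecular coupling may overtake ring closure whenever uncoupled alkyne accumulates, draining material into cyclic dimer and chain oligomers; the coupling may also slow as monovalent copper builds up. The fallback sets out from 3 and 4 and comes back to the route at 6. It makes C18–C19 between two molecules, where bimolecular coupling is the wanted event, and closes the ring at O–C1 instead. Bromination of the alkyne C–H of 3 (N-bromosuccinimide, cat. AgNO3, acetone, rt) should give 12-bromododec-11-yn-1-ol F1. Cadiot–Chodkiewicz cross-coupling of F1 with the terminal alkyne of 4 (cat. CuCl, NH2OH·HCl, aq. EtNH2, MeOH/THF, 0 °C to rt) should give 30-hydroxytriaconta-17,19-diynoic acid F2. Yamaguchi macrolactonization then follows: 2,4,6-trichlorobenzoyl chloride and Et3N in THF should convert F2 into the mixed anhydride 30-hydroxytriaconta-17,19-diynoic 2,4,6-trichlorobenzoic anhydride F3, which is not isolated. Slow addition of that solution to DMAP in toluene at 100 °C should close the lactone and deliver 6.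

Second, the alkylation of step 1. With the hydroxyl free, the alkoxide may compete for the bromide and build ether oligomers, and long exposure to the basic amine complex may move the triple bond inward. The fallback sets out from 1 and comes back at 3, and it removes the alkoxide altogether by a protecting-group detour. 3,4-Dihydro-2H-pyran with cat. PPTS in CH2Cl2 should give the racemic acetal 2-[(10-bromodecyl)oxy]oxane F4. Alkylation of F4 with 2 (1.5 equiv, DMSO, rt) should give 2-(dodec-11-yn-1-yloxy)oxane F5. Methanolysis (cat. TsOH, MeOH, rt) would release 3.

Third, the esterification of step 2. The carbodiimide-activated acid may rearrange by O-to-N acyl shift to an unreactive N-acylurea, and the urea by-product may be hard to separate from the waxy ester. The fallback sets out from 3 and comes back at 5; it forms the alkyl C30–O bond instead of the acyl C1–O bond and uses no carbodiimide. MsCl and Et3N in CH2Cl2 at 0 °C should give dodec-11-yn-1-yl methanesulfonate F6. SN2 displacement by the caesium carboxylate of 4 (Cs2CO3, DMF, 50 °C) should then give 5.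

Further compounds
F1 | step 3 | 12-bromododec-11-yn-1-ol | OCCCCCCCCCCC#CBr
F2 | step 3 | 30-hydroxytriaconta-17,19-diynoic acid | OCCCCCCCCCCC#CC#CCCCCCCCCCCCCCCCC(=O)O
F3 | step 3 | 30-hydroxytriaconta-17,19-diynoic 2,4,6-trichlorobenzoic anhydride | OCCCCCCCCCCC#CC#CCCCCCCCCCCCCCCCC(=O)OC(=O)c1c(Cl)cc(Cl)cc1Cl
F4 | step 1 | 2-[(10-bromodecyl)oxy]oxane (racemic) | BrCCCCCCCCCCOC1CCCCO1
F5 | step 1 | 2-(dodec-11-yn-1-yloxy)oxane (racemic) | C#CCCCCCCCCCCOC1CCCCO1
F6 | step 2 | dodec-11-yn-1-yl methanesulfonate | CS(=O)(=O)OCCCCCCCCCCC#C
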